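In a closed, stirred, isothermal flask, D at 20 mM meets E at 0.900 equiv and the catalyst Q at 1 mol%. Saturday's run is this same flask, followed so far:

- Saturday's (time / s: X / %, D / %): 10.0: 11.8, 87.2; 20.0: 23.4, 75.8

(scatter of a reading: 0.3 percentage points)

1. amount of X in percent of the D charged, at 12 s, 40 s, 80 s and 2.0 min

Between the two readings X rose by a fraction s = 0.0116 s⁻¹ of the D charged. The gain of the second interval over that of the first is 0.983, a ratio from which time drops out, read with a scatter of 0.3 percentage points on each reading, so we take the course so far as a straight line. Dividing the E charge by s gives 77.6 s. This is the run-out time t_out: the time the straight line needs to use up E, the limiting reagent, reckoning one E for each X.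

Now the settings, by hand. The equivalents of E are the numerator of t_out and the ceiling on X, 90.0% of the D charged. The loading of Q enters through s: s over the loading is 1.16 s⁻¹, a reading of the turnovers of each Q per second, so t_out is the E charge over loading times turnover for as long as that pace holds. D had fallen to 75.8% by 20.0 s with the gain ratio above, so within the scatter the line as read shows no dependence on D. The time allowed, 2.0 min, is longer than t_out, so the last point should stand at the ceiling.

Our line gives 13.9% at 12 s and 46.4% at 40 s, and at 80 s, later than t_out, it has reached the ceiling.

The forecast gave 14%, 46%, 86% and 89.5%; its value at 80 s is lower than our ceiling, and it says “some rounding off is likely as E runs out”.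

The flask gives 14.0%, 45.5%, 82.6% and 90.0%.

    E + Q → J (k = 4400 M⁻¹ s⁻¹)
    D + J ⇌ L (K = 13.0 M⁻¹, k = 15000 M⁻¹ s⁻¹)
    L → Z (k = 44.0 s⁻¹)
    Z → Q + X (k = 1.40 s⁻¹)

While E was there (83.4% of its charge at 0.200 min, 25.8% at 1.00 min), Z → Q + X ran with Z as the resting state, at 83.2% of the catalyst charged and then 67.7%, and the step E + Q → J had half of its turnover behind it at 0.644 min, where half of t_out is 0.647 min. X stood at 82.6% at 80 s, and by 2.00 min E was at 0%, Q was back at 100% of the catalyst charged, a tenfold time changed nothing, and 10% of the D charged remained unbound.

Readings and results were generated by integration with made-up constants, noise included.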